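**Retrosynthetic overview** (benzofuran locants are used for the bicyclic core)
- The enabling feature is the vinylogous ester O1–C7a=C3a–C4=O shared by the dihydrofuran and the six-membered ring, next to the C7 triketone. C7a is a former ester carbon and C3a the α-carbon of the C4 ketone (Claisen retron); O1–C2 beside the tertiary carbinol is the retron of a 5-exo epoxide opening.
- Last disconnection: the C7 prenyl group, by Tsuji–Trost alkylation of the C7-H β-triketone 18, with face control from the C5 and C2 substituents.
- Key disconnection: C3a–C7a and O1–C2 of 18, back to the acyclic triacyl ester epoxide 16. Ring order forward: carbocycle first, dihydrofuran second, same flask.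
- 16 comes from the dianion of triacyl ester 12 and the triflate of (2R,3S)-epoxynerol 14 (Sharpless). 12 comes from the (S)-quaternary β-keto acid 9 (chiral enamine alkylation) and methyl 4-methyl-3-oxopentanoate 10.

Key step: step 8

Assumption: the facial sense of the enamine alkylation in step 3 depends on the additive; the L-valine ester with LDA/HMPA in toluene is taken to give the (S)-centre, and the D-valine ester is used if the opposite sense is found.

Step 1
Reactants: 1 methyl 2-methyl-3-oxobutanoate; 2 2-(trimethylsilyl)ethanol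
Product: 3 2-(trimethylsilyl)ethyl 2-methyl-3-oxobutanoate (racemic)
Conditions: DMAP (10 mol%), toluene, reflux, 4 Å MS
Reagents that add atoms: none
Why: DMAP-catalysed transesterification of a β-keto ester, driven by removal of methanol on the sieves; the α-centre is racemic and is erased in step 2.

Step 2
Reactants: 3 2-(trimethylsilyl)ethyl 2-methyl-3-oxobutanoate; 4 L-valine tert-butyl ester (free base)
Product: 5 2-(trimethylsilyl)ethyl (2Z)-3-{[(2S)-1-tert-butoxy-3-methyl-1-oxobutan-2-yl]amino}-2-methylbut-2-enoate
Conditions: AcOH (cat.), 4 Å MS, toluene, 60 °C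
Reagents that add atoms: none
Why: Condensation of the ketone with the primary amine (enamine formation) should give the hydrogen-bonded Z-enamino ester, which places the valine auxiliary next to the carbon to be alkylated.

Step 3
Reactants: 5 the enamino ester; 6 1-bromo-3-methylbut-2-ene (prenyl bromide)
Product: 8 2-(trimethylsilyl)ethyl (2S)-2-methyl-2-(3-methylbut-2-en-1-yl)-3-oxobutanoate, via ketimine 7 (not isolated)
Conditions: LDA (1.2 equiv), toluene, −78 °C; HMPA (2 equiv); 6, −78 → −40 °C; then 10% aq. citric acid, THF, 0 °C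
Reagents that add atoms: water, O
Why: Chiral-auxiliary enamine alkylation: the N-lithiated enamino ester is a chelated aza-enolate whose isopropyl group shields one face, so SN2 C-alkylation by prenyl bromide should set the quaternary (S)-centre, and mild acid hydrolysis of ketimine 7 releases the β-keto ester and returns 4.

Step 4
Reactants: 8 2-(trimethylsilyl)ethyl (2S)-2-methyl-2-(3-methylbut-2-en-1-yl)-3-oxobutanoate
Product: 9 (2S)-2-methyl-2-(3-methylbut-2-en-1-yl)-3-oxobutanoic acid
Conditions: TBAF (1.2 equiv), THF, 0 °C; cold 0.5 M HCl, extraction at 0 °C; used at once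
Reagents that add atoms: none
Why: Fluoride-induced β-elimination of the 2-silylethyl ester frees the carboxylate without hydroxide or strong acid, so neither retro-Claisen cleavage nor protonation of the prenyl alkene is expected; the α,α-disubstituted β-keto acid is kept cold and used at once to avoid decarboxylation.

Step 5
Reactants: 9 (2S)-2-methyl-2-(3-methylbut-2-en-1-yl)-3-oxobutanoic acid; 10 methyl 4-methyl-3-oxopentanoate
Product: 12 methyl (4S)-4-methyl-4-(3-methylbut-2-en-1-yl)-2-(2-methylpropanoyl)-3,5-dioxohexanoate, via acid chloride 11 (not isolated)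
Conditions: 1-chloro-N,N,2-trimethylprop-1-en-1-amine (1.1 equiv), CH2Cl2, 0 °C; then 10, MgCl2, pyridine, CH2Cl2, 0 °C → rt; 1 M HCl work-up
Reagents that add atoms: none
Why: Neutral acid chloride formation with the α-chloroenamine, followed by C-acylation of the chelated magnesium enolate of the β-keto ester (MgCl2/pyridine acylation), should give the triacylmethane as its enol; the quaternary centre has no acidic hydrogen and cannot epimerise.

Step 6
Reactants: 13 nerol [(2Z)-3,7-dimethylocta-2,6-dien-1-ol]
Product: 14 [(2R,3S)-3-methyl-3-(4-methylpent-3-en-1-yl)oxiran-2-yl]methanol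
Conditions: Ti(OiPr)4 (10 mol%), D-(−)-diethyl tartrate (12 mol%), t-BuOOH, 4 Å MS, CH2Cl2, −20 °C
Reagents that add atoms: tert-butyl hydroperoxide, CC(C)(C)OO
Why: Sharpless asymmetric epoxidation of the Z-allylic alcohol; D-(−)-diethyl tartrate should deliver oxygen to the face that gives the (2R,3S)-epoxide, which fixes both side-chain stereocentres (the carbinol carbon directly, the ring CH after inversion in step 8).

Step 7
Reactants: 12 methyl (4S)-4-methyl-4-(3-methylbut-2-en-1-yl)-2-(2-methylpropanoyl)-3,5-dioxohexanoate; 14 [(2R,3S)-3-methyl-3-(4-methylpent-3-en-1-yl)oxiran-2-yl]methanol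
Product: 16 methyl (4S)-4-methyl-4-(3-methylbut-2-en-1-yl)-7-[(2R,3S)-3-methyl-3-(4-methylpent-3-en-1-yl)oxiran-2-yl]-2-(2-methylpropanoyl)-3,5-dioxoheptanoate, via epoxy triflate 15 (not isolated)
Conditions: 12, LDA (2.1 equiv), THF, −78 °C; 15 [from 14, n-BuLi then Tf2O, Et2O, −78 °C] added at −78 °C; AcOH quench at −78 °C
Reagents that add atoms: none
Why: Dianion alkylation: LDA removes the triacylmethine proton and then a proton of the acetyl methyl (the only other acidic site), and the more basic ketone enolate carbon displaces the primary triflate of 15 by SN2 at −78 °C, where neither the epoxide nor the anion-deactivated ester should react; the epoxide stereocentres are untouched.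

Step 8
Reactants: 16 methyl (4S)-4-methyl-4-(3-methylbut-2-en-1-yl)-7-[(2R,3S)-3-methyl-3-(4-methylpent-3-en-1-yl)oxiran-2-yl]-2-(2-methylpropanoyl)-3,5-dioxoheptanoate
Product: 18 (2S,5R)-6-hydroxy-2-[(2S)-2-hydroxy-6-methylhept-5-en-2-yl]-5-methyl-5-(3-methylbut-2-en-1-yl)-7-(2-methylpropanoyl)-2,3-dihydro-1-benzofuran-4(5H)-one, via triketone epoxide 17 (not isolated)
Conditions: LiHMDS (2.1 equiv), THF, −78 → 0 °C; then AcOH (1.0 equiv), DMPU, 45–60 °C; cold 0.5 M HCl work-up
Reagents that add atoms: none
Why: Dieckmann (intramolecular Claisen) condensation followed in the same flask by O-alkylation of a β-triketonate by an epoxide; the closest known reaction types are the Claisen cyclisation of 5-oxo esters to cyclohexane-1,3-diones and the base-mediated closure of 2-(2,3-epoxyalkyl)-1,3-diones and acylphloroglucinols to 2-(1-hydroxyalkyl)dihydrofurans. Two equivalents of LiHMDS give the dianion of 16 (triacylmethanide plus the enolate at C-6 of the chain, the only enolisable ketone position because C-4 is quaternary); the enolate carbon adds to the ester carbonyl in a 6-(enolendo)-exo-trig closure and methoxide leaves, which forms the carbocycle as 17 (C3a–C7a bond). One equivalent of acetic acid then removes the second charge, so the remaining anion sits in the 2-acyl-1,3-dicarbonyl unit around C7; of its three oxygens only the one on C7a reaches the side chain, and it opens the epoxide at the secondary carbon in a 5-exo-tet closure (dihydrofuran ring, O1–C2 bond). The new stereocentre C2 arises by SN2 inversion of the (2R)-oxirane carbon set in step 6, the carbinol carbon keeps its configuration because its C–O bond is not touched, and C5 is a spectator. The step needs (a) Claisen closure faster than attack of the ketone enolate on the epoxide, secured by the lithium counter-ion and the low temperature at which epoxides are inert, (b) ether formation through the oxygen on C7a and not the one on C4, secured by the isobutyryl group, which makes C7 the most acidic site by several pK units and so localises the mono-anion there, and (c) attack at the secondary and not the tertiary epoxide carbon, secured by the anionic SN2 conditions.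

Step 9
Reactants: 18 the C7-H bicyclic triketone; 19 3-methylbut-2-en-1-yl acetate (prenyl acetate)
Product: 20 (2S,5S,7S)-2-[(2S)-2-hydroxy-6-methylhept-5-en-2-yl]-5-methyl-5,7-bis(3-methylbut-2-en-1-yl)-7-(2-methylpropanoyl)-2,3-dihydro-1-benzofuran-4,6(5H,7H)-dione (CNP0250451.1)
Conditions: Pd(PPh3)4 (5 mol%), Et3N (1.2 equiv), THF, 40 °C
Reagents that add atoms: none
Why: Tsuji–Trost allylic alkylation: the soft triethylammonium triketonate of 18 should attack the π-prenyl complex of zerovalent palladium at its unsubstituted terminus, O-allylated material re-ionises and funnels to the C7 quaternary product, and the electrophile should enter the ring face that carries the C5 methyl and the C2 hydrogen, away from the C5 prenyl and the C2 side chain, which gives the (7S) centre.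

**Compound list**
1 | methyl 2-methyl-3-oxobutanoate | CC(=O)C(C)C(=O)OC | starting material
2 | 2-(trimethylsilyl)ethanol | C[Si](C)(C)CCO | starting material
3 | 2-(trimethylsilyl)ethyl 2-methyl-3-oxobutanoate (racemic) | CC(=O)C(C)C(=O)OCC[Si](C)(C)C | intermediate
4 | L-valine tert-butyl ester [tert-butyl (2S)-2-amino-3-methylbutanoate] | CC(C)[C@H](N)C(=O)OC(C)(C)C | starting material
5 | 2-(trimethylsilyl)ethyl (2Z)-3-{[(2S)-1-tert-butoxy-3-methyl-1-oxobutan-2-yl]amino}-2-methylbut-2-enoate | C/C(=C(\C)C(=O)OCC[Si](C)(C)C)N[C@@H](C(C)C)C(=O)OC(C)(C)C | intermediate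
6 | 1-bromo-3-methylbut-2-ene (prenyl bromide) | CC(C)=CCBr | starting material
7 | 2-(trimethylsilyl)ethyl (2S)-3-{[(2S)-1-tert-butoxy-3-methyl-1-oxobutan-2-yl]imino}-2-methyl-2-(3-methylbut-2-en-1-yl)butanoate (ketimine) | CC(=N[C@@H](C(C)C)C(=O)OC(C)(C)C)[C@](C)(CC=C(C)C)C(=O)OCC[Si](C)(C)C | intermediate
8 | 2-(trimethylsilyl)ethyl (2S)-2-methyl-2-(3-methylbut-2-en-1-yl)-3-oxobutanoate | CC(=O)[C@](C)(CC=C(C)C)C(=O)OCC[Si](C)(C)C | intermediate
9 | (2S)-2-methyl-2-(3-methylbut-2-en-1-yl)-3-oxobutanoic acid | CC(=O)[C@](C)(CC=C(C)C)C(=O)O | intermediate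
10 | methyl 4-methyl-3-oxopentanoate | CC(C)C(=O)CC(=O)OC | starting material
11 | (2S)-2-methyl-2-(3-methylbut-2-en-1-yl)-3-oxobutanoyl chloride | CC(=O)[C@](C)(CC=C(C)C)C(=O)Cl | intermediate
12 | methyl (4S)-4-methyl-4-(3-methylbut-2-en-1-yl)-2-(2-methylpropanoyl)-3,5-dioxohexanoate (C-2 is an enolised triacylmethine without fixed configuration) | CC(=O)[C@](C)(CC=C(C)C)C(=O)C(C(=O)C(C)C)C(=O)OC | intermediate
13 | nerol [(2Z)-3,7-dimethylocta-2,6-dien-1-ol] | CC(C)=CCC/C(C)=C\CO | starting material
14 | [(2R,3S)-3-methyl-3-(4-methylpent-3-en-1-yl)oxiran-2-yl]methanol | CC(C)=CCC[C@]1(C)O[C@@H]1CO | intermediate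
15 | [(2R,3S)-3-methyl-3-(4-methylpent-3-en-1-yl)oxiran-2-yl]methyl trifluoromethanesulfonate | CC(C)=CCC[C@]1(C)O[C@@H]1COS(=O)(=O)C(F)(F)F | intermediate
16 | methyl (4S)-4-methyl-4-(3-methylbut-2-en-1-yl)-7-[(2R,3S)-3-methyl-3-(4-methylpent-3-en-1-yl)oxiran-2-yl]-2-(2-methylpropanoyl)-3,5-dioxoheptanoate (C-2 enolised, no fixed configuration) | CC(C)=CCC[C@]1(C)O[C@@H]1CCC(=O)[C@](C)(CC=C(C)C)C(=O)C(C(=O)C(C)C)C(=O)OC | intermediate
17 | (6R)-3,5-dihydroxy-6-methyl-6-(3-methylbut-2-en-1-yl)-2-{[(2R,3S)-3-methyl-3-(4-methylpent-3-en-1-yl)oxiran-2-yl]methyl}-4-(2-methylpropanoyl)cyclohexa-2,4-dien-1-one (dienol form of the cyclised triketone) | CC(C)=CCC[C@]1(C)O[C@@H]1CC2=C(O)C(C(=O)C(C)C)=C(O)[C@@](C)(CC=C(C)C)C2=O | intermediate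
18 | (2S,5R)-6-hydroxy-2-[(2S)-2-hydroxy-6-methylhept-5-en-2-yl]-5-methyl-5-(3-methylbut-2-en-1-yl)-7-(2-methylpropanoyl)-2,3-dihydro-1-benzofuran-4(5H)-one (6-enol of the C7-H triketone; same spatial arrangement at C5 as in 20, the descriptor differs by priority rules only) | CC(C)=CCC[C@](C)(O)[C@@H]1CC2=C(O1)C(C(=O)C(C)C)=C(O)[C@@](C)(CC=C(C)C)C2=O | intermediate
19 | 3-methylbut-2-en-1-yl acetate (prenyl acetate) | CC(C)=CCOC(C)=O | starting material
20 | (2S,5S,7S)-2-[(2S)-2-hydroxy-6-methylhept-5-en-2-yl]-5-methyl-5,7-bis(3-methylbut-2-en-1-yl)-7-(2-methylpropanoyl)-2,3-dihydro-1-benzofuran-4,6(5H,7H)-dione | CC(C)=CCC[C@](C)(O)[C@@H]1CC2=C(O1)[C@@](CC=C(C)C)(C(=O)C(C)C)C(=O)[C@@](C)(CC=C(C)C)C2=O | target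

**Step count**
Total steps: 9. Longest linear sequence: 8 steps (1 → 2 → 3 → 4 → 5 → 7 → 8 → 9); step 6 is the one-step side branch.

**Steps most likely to fail**

Step 8. What may go wrong: the Claisen closure onto an ester whose α-carbon is already an anion may be slower than attack of the ketone enolate on the epoxide (cyclopropane formation, or ether formation through the chain C-5 ketone oxygen). Fallback: the carbocycle is closed before the epoxide is present. It sets out from 12 and 14 and rejoins the route at 17. 12 is cyclised with LDA (2.2 equiv, THF, −78 °C → rt; Dieckmann condensation with no competing electrophile) to the monocyclic triketone F1. 14 is oxidised with Dess–Martin periodinane/NaHCO3 to the epoxy aldehyde F2. Knoevenagel condensation of F1 at its free ring CH with F2, with in situ conjugate reduction by diethyl 2,6-dimethyl-1,4-dihydropyridine-3,5-dicarboxylate (L-proline cat., CH2Cl2, rt; reductive alkylation of a cyclic 1,3-dione), should give 17. 17 is then closed to 18 with Et3N in THF at 45 °C, as in the second half of step 8.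

Step 7. What may go wrong: premature Claisen closure of the dianion before it is alkylated, O-alkylation by the hard triflate, or loss of the epoxy triflate by decomposition. Fallback: the order of the C–C bond formations is changed so that the enolate never faces an acylating group. It sets out from 8 and 14 and returns at 16. The lithium enolate of 8 (LDA, 1.05 equiv, THF, −78 °C; the acetyl methyl is the only acidic site) is alkylated with 15 to give the epoxy keto ester F3. TBAF (THF, 0 °C, pH 5 buffer work-up at 0 °C) gives the epoxy keto acid F4. 1-Chloro-N,N,2-trimethylprop-1-en-1-amine converts it into the acid chloride F5, which acylates the chloride-free magnesium enolate of 10 (from Mg(OEt)2) at carbon to give 16.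

Step 9. What may go wrong: low facial selectivity at C7 (induction only from C5 and C2), O-prenylation that does not revert, or attack at the dimethyl-substituted allyl terminus. Fallback: ligand-controlled, inner-sphere decarboxylative allylation followed by cross-metathesis. It sets out from 18 and returns at 20. Allyl chloroformate/Et3N (CH2Cl2, 0 °C) gives the allyl enol carbonate F6. Pd2(dba)3 with t-Bu-PHOX (whichever enantiomer is matched; THF, rt) effects decarboxylative allylic alkylation to the C7-allyl compound F7. Cross-metathesis with 2-methylbut-2-ene (second-generation Grubbs catalyst, CH2Cl2, 40 °C) turns the allyl into the prenyl group and gives 20; the trisubstituted alkenes should not react.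

**Further compounds**
F1 | step 8 | (6R)-3,5-dihydroxy-6-methyl-6-(3-methylbut-2-en-1-yl)-4-(2-methylpropanoyl)cyclohexa-2,4-dien-1-one | CC(C)C(=O)C1=C(O)[C@@](C)(CC=C(C)C)C(=O)C=C1O
F2 | step 8 | (2S,3S)-3-methyl-3-(4-methylpent-3-en-1-yl)oxirane-2-carbaldehyde | CC(C)=CCC[C@]1(C)O[C@@H]1C=O
F3 | step 7 | 2-(trimethylsilyl)ethyl (2S)-2-methyl-2-(3-methylbut-2-en-1-yl)-5-[(2R,3S)-3-methyl-3-(4-methylpent-3-en-1-yl)oxiran-2-yl]-3-oxopentanoate | CC(C)=CCC[C@]1(C)O[C@@H]1CCC(=O)[C@](C)(CC=C(C)C)C(=O)OCC[Si](C)(C)C
F4 | step 7 | (2S)-2-methyl-2-(3-methylbut-2-en-1-yl)-5-[(2R,3S)-3-methyl-3-(4-methylpent-3-en-1-yl)oxiran-2-yl]-3-oxopentanoic acid | CC(C)=CCC[C@]1(C)O[C@@H]1CCC(=O)[C@](C)(CC=C(C)C)C(=O)O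
F5 | step 7 | (2S)-2-methyl-2-(3-methylbut-2-en-1-yl)-5-[(2R,3S)-3-methyl-3-(4-methylpent-3-en-1-yl)oxiran-2-yl]-3-oxopentanoyl chloride | CC(C)=CCC[C@]1(C)O[C@@H]1CCC(=O)[C@](C)(CC=C(C)C)C(=O)Cl
F6 | step 9 | (2S,5R)-2-[(2S)-2-hydroxy-6-methylhept-5-en-2-yl]-5-methyl-5-(3-methylbut-2-en-1-yl)-7-(2-methylpropanoyl)-4-oxo-2,3,4,5-tetrahydro-1-benzofuran-6-yl prop-2-en-1-yl carbonate | CC(C)=CCC[C@](C)(O)[C@@H]1CC2=C(O1)C(C(=O)C(C)C)=C(OC(=O)OCC=C)[C@@](C)(CC=C(C)C)C2=O
F7 | step 9 | (2S,5S,7S)-2-[(2S)-2-hydroxy-6-methylhept-5-en-2-yl]-5-methyl-5-(3-methylbut-2-en-1-yl)-7-(2-methylpropanoyl)-7-(prop-2-en-1-yl)-2,3-dihydro-1-benzofuran-4,6(5H,7H)-dione | CC(C)=CCC[C@](C)(O)[C@@H]1CC2=C(O1)[C@@](CC=C)(C(=O)C(C)C)C(=O)[C@@](C)(CC=C(C)C)C2=O
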